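**Retrosynthetic overview**
1. Last step: acidolysis of three 4-methoxybenzyl ethers unmasks the 4-hydroxy-2-pyridone and the phenol.
2. C5'–C6' (sp3–sp2) disconnection: Negishi coupling of a primary alkyl iodide with (E)-2-bromobut-2-ene installs the E-trisubstituted alkene.
3. Key disconnection C3(pyridine)–C1'(acyl): a 3-zincated 2,4-dialkoxy-5-arylpyridine opens meso-2,4-dimethylglutaric anhydride enantioselectively (proposed new step; it fixes C2' and C4' together). The remaining CO2H is then taken to CH2I.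
4. The pyridine nucleophile comes from 5-bromo-2,4-dichloropyridine by double SNAr and Suzuki coupling.
5. No ring is built: the pyridine and benzene rings are bought, and the pyridone is only unmasked at the end.

Assumption: the target is the drawn 4-hydroxy-2(1H)-pyridone tautomer with a (2S,4R,6E)-2,4,6-trimethyloct-6-enoyl chain (descriptors derived from the given SMILES; the two methyl groups are syn), and the alkenyl bromide is bought as the pure E isomer.

Abbreviations: PMB = 4-methoxybenzyl; Ar = 2,4-bis(PMB-oxy)-5-[4-(PMB-oxy)phenyl]pyridin-3-yl.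

**Route**

Step 1
Reactants: 1 5-bromo-2,4-dichloropyridine
Product: 2 5-bromo-2,4-bis(PMB-oxy)pyridine
Conditions: PMBOH (2.4 equiv), NaH (2.5 equiv), DMF, 0 → 80 °C
Reagents that add atoms: 4-methoxybenzyl alcohol, COc1ccc(CO)cc1
Why: Both chlorides sit at positions activated by the ring nitrogen (2 and 4) and are displaced by the alkoxide in a double nucleophilic aromatic substitution (SNAr), while the 5-bromide, meta to nitrogen, is inert.

Step 2
Reactants: 2 5-bromo-2,4-bis(PMB-oxy)pyridine; 3 [4-(PMB-oxy)phenyl]boronic acid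
Product: 4 2,4-bis(PMB-oxy)-5-[4-(PMB-oxy)phenyl]pyridine (ArH)
Conditions: Pd(PPh3)4 (5 mol %), K2CO3, 1,4-dioxane/H2O, 90 °C
Reagents that add atoms: none
Why: Suzuki–Miyaura coupling at the only C–Br bond installs the protected 4-hydroxyphenyl group at C5, and the PMB ethers are stable to aqueous carbonate.

Step 3
Reactants: 4 2,4-bis(PMB-oxy)-5-[4-(PMB-oxy)phenyl]pyridine (ArH); 5 meso-2,4-dimethylglutaric anhydride (cis; (3R,5S)-3,5-dimethyloxane-2,6-dione)
Product: 8 (2R,4S)-5-Ar-2,4-dimethyl-5-oxopentanoic acid, via aryllithium 6 (not isolated), via arylzinc chloride 7 (not isolated)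
Conditions: lithium 2,2,6,6-tetramethylpiperidide (from 2,2,6,6-tetramethylpiperidine and n-butyllithium), THF, −78 °C; ZnCl2, −78 °C → rt; then 5 (1.3 equiv), [Rh(cod)Cl]2 (4 mol %), (S)-4-tert-butyl-2-[2-(diphenylphosphanyl)phenyl]-4,5-dihydrooxazole ((S)-t-Bu-PHOX, 8 mol %; ligand antipode chosen so that the (2R,4S) acid results), THF/DMF, 50 °C; aq. citric acid work-up
Reagents that add atoms: none
Why: Proposed new method: the C3–H flanked by two alkoxy groups is removed by directed ortho-metalation and the lithium species is transmetalated to zinc; a monovalent rhodium–phosphinooxazoline catalyst then takes the pyridyl group from zinc, inserts into one of the two enantiotopic acyl C–O bonds of the meso anhydride (enantio-determining; the chiral P,N pocket must select the carbonyl next to the (S)-configured carbon) and reductively eliminates the hindered aryl ketone as its zinc carboxylate, which is inert to further addition, so the key pyridine–acyl bond is formed and both stereocenters (already cis in 5, neither C–H touched) are fixed in the absolute sense in one step; the closest known reaction type is the rhodium- or palladium-catalysed enantioselective acylative ring opening of meso cyclic anhydrides by simple alkylzinc or phenylzinc reagents, which has not been shown for a heteroarylzinc or a 2,6-dialkoxy-substituted arylzinc nucleophile.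

Step 4
Reactants: 8 (2R,4S)-5-Ar-2,4-dimethyl-5-oxopentanoic acid
Product: 9 (2S,4R)-1-Ar-5-hydroxy-2,4-dimethylpentan-1-one
Conditions: BH3·THF (1.5 equiv), THF, −10 → 0 °C; then H2O
Reagents that add atoms: none
Why: Borane reduces the carboxylic acid through its acyloxyborane much faster than the twisted, sterically shielded di-ortho-alkoxyaryl ketone (chemoselective borane reduction), and neither stereocenter is touched.

Step 5
Reactants: 9 (2S,4R)-1-Ar-5-hydroxy-2,4-dimethylpentan-1-one
Product: 10 (2S,4R)-1-Ar-5-iodo-2,4-dimethylpentan-1-one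
Conditions: I2, PPh3, imidazole, CH2Cl2, 0 °C → rt
Reagents that add atoms: iodine, II
Why: The Appel reaction turns the primary alcohol into the iodide by SN2 displacement of the oxyphosphonium under imidazole-buffered conditions that leave the ketone α-stereocenter and the PMB ethers intact.

Step 6
Reactants: 10 (2S,4R)-1-Ar-5-iodo-2,4-dimethylpentan-1-one; 11 (E)-2-bromobut-2-ene
Product: 13 (2S,4R,6E)-1-Ar-2,4,6-trimethyloct-6-en-1-one, via alkylzinc iodide 12 (not isolated)
Conditions: Zn dust (activated), LiCl, THF, 40 °C; then 11, Pd2(dba)3 (2.5 mol %), 2-dicyclohexylphosphino-2',6'-dimethoxybiphenyl (SPhos, 10 mol %), THF, rt → 40 °C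
Reagents that add atoms: none
Why: Zinc insertion gives a ketone-tolerant alkylzinc iodide that undergoes Negishi coupling with the alkenyl bromide under zerovalent palladium with retention of the E geometry, forming the C5'–C6' bond.

Step 7
Reactants: 13 (2S,4R,6E)-1-Ar-2,4,6-trimethyloct-6-en-1-one
Product: 14 4-hydroxy-5-(4-hydroxyphenyl)-3-[(2S,4R,6E)-2,4,6-trimethyloct-6-enoyl]pyridin-2(1H)-one
Conditions: TFA (10 vol %), pentamethylbenzene (10 equiv), CH2Cl2, 0 °C
Reagents that add atoms: none
Why: The two pyridyl PMB ethers and the phenolic PMB ether ionise in dilute acid (acidolytic SN1-type deprotection) and the benzyl cations are trapped by pentamethylbenzene, so the trisubstituted alkene and the ketone α-stereocenter survive and the 4-hydroxy-2-pyridone is released.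

**Compound list** (PMB and Ar as defined above)
1 | 5-bromo-2,4-dichloropyridine | Clc1cc(Cl)c(Br)cn1 | starting material
2 | 5-bromo-2,4-bis(PMB-oxy)pyridine | Brc1cnc(OCc2ccc(OC)cc2)cc1OCc1ccc(OC)cc1 | intermediate
3 | [4-(PMB-oxy)phenyl]boronic acid | OB(O)c1ccc(OCc2ccc(OC)cc2)cc1 | starting material
4 | 2,4-bis(PMB-oxy)-5-[4-(PMB-oxy)phenyl]pyridine (ArH) | c1c(OCc2ccc(OC)cc2)ncc(-c2ccc(OCc3ccc(OC)cc3)cc2)c1OCc1ccc(OC)cc1 | intermediate
5 | meso-2,4-dimethylglutaric anhydride, (3R,5S)-3,5-dimethyloxane-2,6-dione | C[C@@H]1C[C@H](C)C(=O)OC1=O | starting material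
6 | aryllithium ArLi | [Li]c1c(OCc2ccc(OC)cc2)ncc(-c2ccc(OCc3ccc(OC)cc3)cc2)c1OCc1ccc(OC)cc1 | intermediate
7 | arylzinc chloride ArZnCl | Cl[Zn]c1c(OCc2ccc(OC)cc2)ncc(-c2ccc(OCc3ccc(OC)cc3)cc2)c1OCc1ccc(OC)cc1 | intermediate
8 | (2R,4S)-5-Ar-2,4-dimethyl-5-oxopentanoic acid | OC(=O)[C@H](C)C[C@H](C)C(=O)c1c(OCc2ccc(OC)cc2)ncc(-c2ccc(OCc3ccc(OC)cc3)cc2)c1OCc1ccc(OC)cc1 | intermediate
9 | (2S,4R)-1-Ar-5-hydroxy-2,4-dimethylpentan-1-one | OC[C@H](C)C[C@H](C)C(=O)c1c(OCc2ccc(OC)cc2)ncc(-c2ccc(OCc3ccc(OC)cc3)cc2)c1OCc1ccc(OC)cc1 | intermediate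
10 | (2S,4R)-1-Ar-5-iodo-2,4-dimethylpentan-1-one | IC[C@H](C)C[C@H](C)C(=O)c1c(OCc2ccc(OC)cc2)ncc(-c2ccc(OCc3ccc(OC)cc3)cc2)c1OCc1ccc(OC)cc1 | intermediate
11 | (E)-2-bromobut-2-ene | C/C=C(\C)Br | starting material
12 | [(2R,4S)-5-Ar-2,4-dimethyl-5-oxopentyl]zinc iodide | I[Zn]C[C@H](C)C[C@H](C)C(=O)c1c(OCc2ccc(OC)cc2)ncc(-c2ccc(OCc3ccc(OC)cc3)cc2)c1OCc1ccc(OC)cc1 | intermediate
13 | (2S,4R,6E)-1-Ar-2,4,6-trimethyloct-6-en-1-one | C/C=C(\C)C[C@H](C)C[C@H](C)C(=O)c1c(OCc2ccc(OC)cc2)ncc(-c2ccc(OCc3ccc(OC)cc3)cc2)c1OCc1ccc(OC)cc1 | intermediate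
14 | 4-hydroxy-5-(4-hydroxyphenyl)-3-[(2S,4R,6E)-2,4,6-trimethyloct-6-enoyl]pyridin-2(1H)-one | C/C=C(\C)C[C@H](C)C[C@H](C)C(=O)c1c(O)c(-c2ccc(O)cc2)c[nH]c1=O | target

**Step count and risk**
Total step count: 7. Longest linear sequence: 7 steps (1 → 14).

The three steps most likely to fail:

Step 3 (proposed new desymmetrising acylation). The risks are metalation away from C3, slow transfer of the hindered pyridyl group from zinc to rhodium, decarbonylation, and low or opposite enantioselectivity. The fallback uses known chemistry only; it sets out from anhydride 5 and comes back at keto acid 8. Cinchona-alkaloid-mediated methanolysis of 5 (MeOH, (DHQD)2AQN or its pseudo-enantiomer (DHQ)2AQN, whichever gives the needed half-ester, Et2O, −40 °C) gives (2S,4R)-5-methoxy-2,4-dimethyl-5-oxopentanoic acid F1. Oxalyl chloride with catalytic DMF in CH2Cl2 at 0 °C converts it into methyl (2R,4S)-5-chloro-2,4-dimethyl-5-oxopentanoate F2. Negishi acylation of F2 with arylzinc chloride 7 (made from 4 as in step 3; Pd(PPh3)4, THF, 0 °C → rt) gives methyl (2R,4S)-5-Ar-2,4-dimethyl-5-oxopentanoate F3. Neutral ester hydrolysis with Me3SnOH in 1,2-dichloroethane at 70 °C then gives 8 without epimerisation.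

Step 4 (acid reduced beside a ketone). The risk is over-reduction of the ketone, possibly by intramolecular hydride delivery. The fallback sets out from 8 and comes back at 9, lowering the oxidation level in two selective stages. Thioesterification of 8 (EtSH, EDC·HCl, cat. DMAP, CH2Cl2) gives S-ethyl (2R,4S)-5-Ar-2,4-dimethyl-5-oxopentanethioate F4. Fukuyama reduction (Et3SiH, Pd/C, acetone, rt) gives (2R,4S)-5-Ar-2,4-dimethyl-5-oxopentanal F5. NaBH4 in EtOH/CH2Cl2 at −78 °C reduces only the aldehyde and gives 9.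

Step 6 (alkylzinc formation and sp3–sp2 coupling beside a ketone). The risks are cyclisation of the organozinc onto the ketone, protodezincation and loss of alkene geometry. The fallback sets out from iodide 10 and comes back at 13 without any preformed organometallic: nickel-catalysed reductive cross-electrophile coupling of 10 with 11 (NiI2 10 mol %, 4,4'-di-tert-butyl-2,2'-bipyridine, Mn powder, DMA, rt) joins the two halides directly with retention of the E geometry. It makes no new compound (none F0).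

**Further compounds**
F1 | step 3 | (2S,4R)-5-methoxy-2,4-dimethyl-5-oxopentanoic acid | COC(=O)[C@H](C)C[C@H](C)C(=O)O
F2 | step 3 | methyl (2R,4S)-5-chloro-2,4-dimethyl-5-oxopentanoate | COC(=O)[C@H](C)C[C@H](C)C(Cl)=O
F3 | step 3 | methyl (2R,4S)-5-Ar-2,4-dimethyl-5-oxopentanoate | COC(=O)[C@H](C)C[C@H](C)C(=O)c1c(OCc2ccc(OC)cc2)ncc(-c2ccc(OCc3ccc(OC)cc3)cc2)c1OCc1ccc(OC)cc1
F4 | step 4 | S-ethyl (2R,4S)-5-Ar-2,4-dimethyl-5-oxopentanethioate | CCSC(=O)[C@H](C)C[C@H](C)C(=O)c1c(OCc2ccc(OC)cc2)ncc(-c2ccc(OCc3ccc(OC)cc3)cc2)c1OCc1ccc(OC)cc1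
F5 | step 4 | (2R,4S)-5-Ar-2,4-dimethyl-5-oxopentanal | O=C[C@H](C)C[C@H](C)C(=O)c1c(OCc2ccc(OC)cc2)ncc(-c2ccc(OCc3ccc(OC)cc3)cc2)c1OCc1ccc(OC)cc1
F0 | step 6 | none | none
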